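**Retrosynthetic overview**
1. Target 12 ⇐ meso bisphenol 11 by a catalyst-controlled mono-O-methylation that selects one of the two enantiotopic rings and so fixes the absolute configuration.
2. 11 ⇐ meso oxolane 9 (galgravin) by twofold aryl C–H borylation/oxidation; 9 ⇐ bis-phenol oxolane 8 by O-methylation.
3. Oxolane 8 ⇐ cyclobutane 6 by oxidative ring expansion (O inserted into the diaryl C–C bond via a bis(quinone methide)); C3/C4 come from the cyclobutane, C2/C5 are set under thermodynamic control.
4. Cyclobutane 6 ⇐ head-to-head photodimer of (E)-isoeugenol 5.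
5. 5 ⇐ 2-bromophenol 1 + (E)-propenylboronic acid 4 (methoxylation, bromination, Suzuki). Ring order: cyclobutane, then oxolane.

Assumption: which of the two pseudo-enantiomeric catalysts in step 8 gives 12 rather than its mirror image cannot be predicted and is assigned by experiment.

**Step 1**
Reactants: 1 2-bromophenol
Product: 2 2-methoxyphenol (guaiacol)
Conditions: NaOMe (4 equiv), CuI (10 mol%), MeOH/DMF, 110 °C (sealed); aq. HCl work-up
Reagents that add atoms: sodium methoxide, C[O-].[Na+]
Why: Copper-catalysed Ullmann-type methoxylation of the aryl bromide, which tolerates the ortho phenoxide as in the classical bromophenol-to-methoxyphenol conversions; no stereocentre is involved.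

**Step 2**
Reactants: 2 2-methoxyphenol
Product: 3 4-bromo-2-methoxyphenol
Conditions: NBS (1.0 equiv), MeCN, 0 °C
Reagents that add atoms: N-bromosuccinimide, O=C1CCC(=O)N1Br
Why: Electrophilic aromatic bromination in which the free OH is the stronger director, so bromine enters para to it.

**Step 3**
Reactants: 3 4-bromo-2-methoxyphenol; 4 (E)-prop-1-en-1-ylboronic acid
Product: 5 2-methoxy-4-[(E)-prop-1-enyl]phenol ((E)-isoeugenol)
Conditions: Pd(dppf)Cl2 (3 mol%), K2CO3 (3 equiv), dioxane/H2O 4:1, 80 °C
Reagents that add atoms: none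
Why: Suzuki–Miyaura coupling, which tolerates the free phenol with excess base and transfers the alkenyl group with retention of the (E) geometry.

**Step 4**
Reactants: 5 2-methoxy-4-[(E)-prop-1-enyl]phenol (2 equiv)
Product: 6 4,4'-[(1R,2S,3R,4S)-3,4-dimethylcyclobutane-1,2-diyl]bis(2-methoxyphenol) (meso; r-1,c-2,t-3,t-4)
Conditions: hν (Pyrex, λ > 300 nm), degassed benzene, ca. 1 M, 10 °C; recovered E/Z-5 re-isomerised (cat. I2) and recycled
Reagents that add atoms: none
Why: [2+2] photodimerisation through the π-stacked singlet excimer of the electron-rich (E)-arylpropene (the behaviour of (E)-anethole), which is head-to-head and suprafacial on both alkenes, so the aryls end up cis, the methyls cis and each aryl trans to its neighbouring methyl; this sets the erythro methyl pair that becomes C3/C4 of the oxolane.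

**Step 5**
Reactants: 6 4,4'-[(1R,2S,3R,4S)-3,4-dimethylcyclobutane-1,2-diyl]bis(2-methoxyphenol)
Product: 8 4,4'-[(2R,3R,4S,5S)-3,4-dimethyloxolane-2,5-diyl]bis(2-methoxyphenol) (meso), via bis(quinone methide) 7 (not isolated)
Conditions: FeCl3·6H2O (2.2 equiv), acetone/H2O 5:1, 0 °C to rt; then 1 M HCl, rt, 12 h
Reagents that add atoms: water, O
Why: Oxidative ring expansion (net insertion of O into the C1–C2 bond), in which one-electron oxidation of both phenols cleaves the strained, doubly benzylic bond to bis(p-quinone methide) 7 without touching the methyl-bearing carbons, hydration of one quinone methide and intramolecular 1,6-oxa-addition to the other then close the oxolane (the biomimetic 8–8' quinone-methide manifold, established for oxidative opening of bis(4-hydroxyaryl)cyclobutanes), and acid equilibration by reversible quinone-methide formation places each aryl trans to its neighbouring methyl at C2 and C5.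

**Step 6**
Reactants: 8 4,4'-[(2R,3R,4S,5S)-3,4-dimethyloxolane-2,5-diyl]bis(2-methoxyphenol)
Product: 9 (2R,3R,4S,5S)-2,5-bis(3,4-dimethoxyphenyl)-3,4-dimethyloxolane (meso; galgravin)
Conditions: MeI (3 equiv), K2CO3, acetone, reflux
Reagents that add atoms: iodomethane, CI
Why: Williamson O-methylation of both phenols under basic conditions, which cannot ionise the benzylic ether positions, so all four stereocentres are untouched.

**Step 7**
Reactants: 9 (2R,3R,4S,5S)-2,5-bis(3,4-dimethoxyphenyl)-3,4-dimethyloxolane
Product: 11 5,5'-[(2R,3R,4S,5S)-3,4-dimethyloxolane-2,5-diyl]bis(2,3-dimethoxyphenol) (meso), via bis(pinacolboronate) 10 (not isolated)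
Conditions: [Ir(OMe)(cod)]2 (3 mol%), Me4phen (6 mol%), B2pin2 (3 equiv), THF, 80 °C; then 30% H2O2, aq. NaOH, 0 °C
Reagents that add atoms: bis(pinacolato)diboron, CC1(C)OB(OC1(C)C)B1OC(C)(C)C(C)(C)O1 (boron carried in 10 only); hydrogen peroxide, OO (phenolic oxygen of 11)
Why: Sterically governed iridium-catalysed aromatic C–H borylation, which should favour C5' because it is the only ring C–H not flanked by the bulky oxolanyl group (C2' lies between oxolane and OMe, C6' is ortho to the oxolane, and borylation ortho to OMe is known for para-substituted anisoles), followed by boronate oxidation with retention at the aryl carbon; no stereocentre is affected.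

**Step 8**
Reactants: 11 5,5'-[(2R,3R,4S,5S)-3,4-dimethyloxolane-2,5-diyl]bis(2,3-dimethoxyphenol)
Product: 12 5-[(2S,3S,4R,5R)-3,4-dimethyl-5-(3,4,5-trimethoxyphenyl)oxolan-2-yl]-2,3-dimethoxyphenol
Conditions: MeI (1.05 equiv), Cat* (10 mol%; quinidine- or quinine-derived N-(9-anthracenylmethyl)ammonium bromide carrying a C9 3,5-bis(trifluoromethyl)phenylurea, whichever pseudo-enantiomer gives 12), powdered K2CO3, toluene/CHCl3 9:1, −20 °C, stopped near 90% conversion
Reagents that add atoms: iodomethane, CI
Why: Proposed new method: enantiotopic-group-selective O-methylation of a meso bisphenol under bifunctional chiral phase-transfer catalysis, in which the ammonium centre extracts one phenoxide as a tight ion pair while the urea N–H donors and the anthracenyl surface hold the second, neutral aryl ring, so that the catalyst spans both cis-aryl groups and reads the mirror plane of the oxolane, SN2 methyl transfer to the ion-paired phenoxide on the (R)-configured benzylic arm then turns the meso core into the (2S,3S,4R,5R) array without touching any bond to a stereocentre, and any over-methylation removes the minor enantiomer faster and so raises the ee; the closest known reaction types are cation-directed enantioselective O-alkylation of bisphenols under chiral phase-transfer catalysis and peptide-catalysed remote desymmetrising acylation of bisphenols.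

**Compound list**
1 | 2-bromophenol | Oc1ccccc1Br | starting material
2 | 2-methoxyphenol | COc1ccccc1O | intermediate
3 | 4-bromo-2-methoxyphenol | COc1cc(Br)ccc1O | intermediate
4 | (E)-prop-1-en-1-ylboronic acid | C/C=C/B(O)O | starting material
5 | 2-methoxy-4-[(E)-prop-1-enyl]phenol | C/C=C/c1ccc(O)c(OC)c1 | intermediate
6 | 4,4'-[(1R,2S,3R,4S)-3,4-dimethylcyclobutane-1,2-diyl]bis(2-methoxyphenol), meso | COc1cc(ccc1O)[C@@H]1[C@H](c2ccc(O)c(OC)c2)[C@@H](C)[C@H]1C | intermediate
7 | 4,4'-[(2R,3S)-2,3-dimethylbutane-1,4-diylidene]bis(2-methoxycyclohexa-2,5-dien-1-one), meso, exocyclic C=C geometry undefined | C[C@H](C=C1C=CC(=O)C(OC)=C1)[C@@H](C)C=C1C=CC(=O)C(OC)=C1 | intermediate (not isolated)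
8 | 4,4'-[(2R,3R,4S,5S)-3,4-dimethyloxolane-2,5-diyl]bis(2-methoxyphenol), meso | COc1cc(ccc1O)[C@H]1O[C@@H](c2ccc(O)c(OC)c2)[C@H](C)[C@@H]1C | intermediate
9 | (2R,3R,4S,5S)-2,5-bis(3,4-dimethoxyphenyl)-3,4-dimethyloxolane, meso | COc1ccc(cc1OC)[C@H]1O[C@@H](c2ccc(OC)c(OC)c2)[C@H](C)[C@@H]1C | intermediate
10 | (2R,3R,4S,5S)-2,5-bis[3,4-dimethoxy-5-(4,4,5,5-tetramethyl-1,3,2-dioxaborolan-2-yl)phenyl]-3,4-dimethyloxolane, meso | COc1cc(cc(B2OC(C)(C)C(C)(C)O2)c1OC)[C@H]1O[C@@H](c2cc(OC)c(OC)c(B3OC(C)(C)C(C)(C)O3)c2)[C@H](C)[C@@H]1C | intermediate (not isolated)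
11 | 5,5'-[(2R,3R,4S,5S)-3,4-dimethyloxolane-2,5-diyl]bis(2,3-dimethoxyphenol), meso | COc1cc(cc(O)c1OC)[C@H]1O[C@@H](c2cc(O)c(OC)c(OC)c2)[C@H](C)[C@@H]1C | intermediate
12 | 5-[(2S,3S,4R,5R)-3,4-dimethyl-5-(3,4,5-trimethoxyphenyl)oxolan-2-yl]-2,3-dimethoxyphenol | COc1cc([C@H]2O[C@@H](c3cc(OC)c(OC)c(OC)c3)[C@H](C)[C@@H]2C)cc(O)c1OC | target

Total step count: 8. Longest linear sequence: 8 steps (1 to 12).

**Steps most likely to fail**

Step 8 (the proposed new method) may give low ee because the two phenols are remote from the stereocentres. The fallback uses known chemistry, sets out from 11 and comes back at 12: unselective Williamson mono-methylation (MeI 0.9 equiv, K2CO3, acetone, unreacted 11 recycled) gives 12 as the racemate together with the enantiomer of 12 F5, and the two are separated by preparative chromatography on a polysaccharide chiral stationary phase.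

Step 7 may borylate sluggishly or at the wrong position, because C5' is ortho to a methoxy group that is itself buttressed by its neighbour. The fallback sets out from 8 (before the O-methylation of step 6) and comes back at 11: NBS (2.1 equiv, MeCN, 0 °C) brominates each ring ortho to its free OH to give the dibromo bisphenol F3, MeI/K2CO3 gives the dibromide F4, and palladium-catalysed hydroxylation (Pd2(dba)3, t-BuXPhos, KOH, dioxane/H2O, 100 °C) converts both C–Br bonds into the phenols of 11.

Step 4 may be drained by E/Z isomerisation, give other dimers, or suffer from phenol photochemistry. The fallback sets out from 5 and comes back at 6: two molecules of 5 are tied through their phenols with i-Pr2SiCl2/imidazole (DMF) to the bis(aryloxy)silane F1, irradiation at high dilution (Pyrex, MeCN, 5 mM) can then only close the head-to-head cis-diaryl cyclobutane as the silylene-bridged dimer F2, and TBAF/AcOH in THF releases 6.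

**Further compounds**
F1 | step 4 | bis{2-methoxy-4-[(E)-prop-1-enyl]phenoxy}di(propan-2-yl)silane | CC(C)[Si](Oc1ccc(/C=C/C)cc1OC)(Oc1ccc(/C=C/C)cc1OC)C(C)C
F2 | step 4 | O,O'-di(propan-2-yl)silylene-bridged 4,4'-[(1R,2S,3R,4S)-3,4-dimethylcyclobutane-1,2-diyl]bis(2-methoxyphenol) | CC(C)[Si]1(C(C)C)Oc2ccc(cc2OC)[C@@H]2[C@H](c3ccc(O1)c(OC)c3)[C@@H](C)[C@H]2C
F3 | step 7 | 4,4'-[(2R,3R,4S,5S)-3,4-dimethyloxolane-2,5-diyl]bis(2-bromo-6-methoxyphenol) | COc1cc(cc(Br)c1O)[C@H]1O[C@@H](c2cc(Br)c(O)c(OC)c2)[C@H](C)[C@@H]1C
F4 | step 7 | (2R,3R,4S,5S)-2,5-bis(3-bromo-4,5-dimethoxyphenyl)-3,4-dimethyloxolane | COc1cc(cc(Br)c1OC)[C@H]1O[C@@H](c2cc(Br)c(OC)c(OC)c2)[C@H](C)[C@@H]1C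
F5 | step 8 | 5-[(2R,3R,4S,5S)-3,4-dimethyl-5-(3,4,5-trimethoxyphenyl)oxolan-2-yl]-2,3-dimethoxyphenol | COc1cc([C@@H]2O[C@H](c3cc(OC)c(OC)c(OC)c3)[C@@H](C)[C@H]2C)cc(O)c1OC
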